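The second catalyst is the worker of this flask: free catalyst opens the substrate, the second catalyst takes up the open intermediate as catalyst intermediate, and reagent turns that into product and frees the second catalyst again. We count its turnovers.

common to all: free catalyst 2.5 mol%; second catalyst 15 mol%
- elm: substrate 0.0020 M; reagent 2.2 equiv; run made earlier
- maple: substrate 0.0020 M; reagent 0.75 equiv; run made earlier
- south-east: substrate 0.0020 M; reagent 1.50 equiv; time 2.0 min
- south: substrate 0.0040 M; reagent 1.50 equiv; time 2.0 min
- north: substrate 0.0080 M; reagent 1.50 equiv; time 2.0 min
- west: substrate 0.015 M; reagent 1.50 equiv; time 2.0 min

| run | time / s | product / % | substrate / % |
|---|---|---|---|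
| elm | 10.0 | 86.3 | 0 |
| elm | 15.0 | 92.5 | 0.1 |
| elm | 25.0 | 95.5 | 0 |
| maple | 10.0 | 54.3 | 0 |
| maple | 25.0 | 63.6 | 0 |

(standard deviation of a reading: 0.3 percentage points)

- product is meant together with its crystals
- solid, in amounts per volume of the solution: crystals
- reactions considered so far: reagent + catalyst intermediate -> second catalyst + product; crystals <-> product; second catalyst + open intermediate <-> catalyst intermediate; second catalyst -> spent catalyst; substrate + free catalyst -> free catalyst + open intermediate
- a step back or a flat step of under half a point counts as no turn
- "hardly changes" means that all values lie within two and a half points (for a concentration: within two and a half percent of the largest)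
- no earlier run changes the charge of free catalyst; that part of a forecast is a guess
- no earlier run changes the charge of second catalyst; that part of a forecast is a guess

1. amount of product at the end, in percent of the substrate charged for south-east, south, north, west, in this order
2. how that number moves from the first to the last of them (hardly changes / rises all the way / rises, then falls / falls, then rises / falls all the way)

1. The main cycle by itself. If the second catalyst lived on, the reagent at 1.50 equiv would cover the substrate, and c(substrate) would bound the product. We keep 6.67 as the turnover need, the product wanted per second catalyst charged for full conversion. South-east, south, north and west share the loading 15 mol%, so they share this need.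

2. Add the passing of second catalyst into spent catalyst. In the elm run substrate reads 0% at 10.0 s, so what is not yet product is open intermediate or catalyst intermediate. Its logarithm falls at 0.120 s⁻¹ at first and then at 0.0511 s⁻¹, slower. We read this as the second catalyst fading, with a half-life of about 6.06 s. By 25.0 s, some 4.13 such half-lives on, the elm count is 6.37, still below the need.

3. Add less reagent. The maple run has counted 4.24 by 25.0 s, and its reagent caps it at 5.00. South-east has the same c(substrate) and a reagent charge between those two runs, so we place its count between 4.24 and 6.37, lower than the need. Our window for its product is 63.6% to 95.5%.

4. Add concentration. The passing into spent catalyst is first order, so the second catalyst's life stays put, while each turnover begins with a bimolecular meeting with open intermediate. At fixed equivalents and loading, we therefore take the turnovers that the second catalyst can offer within its life to grow with c(substrate), while the count itself cannot pass the need, which the substrate charged sets. Crystals are counted with product and do not enter the count. Maple's count, scaled in this way to south, offers 8.48 turnovers as an estimate, above the need. We expect south to come close to full conversion, with north and west level beside it.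

The forecast gives 90%, 98%, 99.7% and 100%, shape rises all the way, on the ground that “Doubling concentration doubles the exposure”. Its south-east point lies inside our wider window.

The flask gives 91.6%, 99.9%, 100% and 100%, shape rises all the way.

    reagent + catalyst intermediate → second catalyst + product (k = 27000 M⁻¹ s⁻¹)
    crystals ⇌ product, rate k2*(cs2 - [product]) while solid is left; crystals form when [product] > cs2 (solubility = 1.10 mM, k = 0.590 s⁻¹)
    second catalyst + open intermediate ⇌ catalyst intermediate (K = 29.0 M⁻¹, k = 2500 M⁻¹ s⁻¹)
    second catalyst → spent catalyst (k = 0.0910 s⁻¹)
    substrate + free catalyst → free catalyst + open intermediate (k = 18000 M⁻¹ s⁻¹)

In south-east at 0.0129 min, the forward capture of second catalyst by open intermediate ran at 24 times the rate of its passing into spent catalyst, whose half-life by that path alone is 0.13 min, shorter than the run of 2.0 min. By 2.00 min south-east held spent catalyst at >99.9% and open intermediate at 8.43%, with a count of 6.11 against the need of 6.67. South, with the same loading at 0.0040 M, counted 6.66 and held open intermediate at 0.133%.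

The runs are calculated with constants of no real substance; the scatter is artificial.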